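**Plan**

- Numbering: oxolane O1, C2 (aryl ring B), C3 (CH2OH), C4 (aroyl ring A), C5; rings A and B are the two 4-hydroxy-3,5-dimethoxyphenyl rings.
- Retrosynthesis cuts O1–C2 first (to an open-chain keto diol), then the bond from C4 to the ketone carbon (aldol), then C2–C3 (Stobbe condensation); this leaves syringaldehyde, used twice, and dimethyl succinate.
- Forward: the succinate unit (C5, C4, C3 and the CH2OH carbon) is joined to the ring B aldehyde carbon, held as a γ-butyrolactone, extended at C4 with the ring A aldehyde, opened by reduction and oxidised to the aryl ketone; the oxolane, the only new ring, closes last.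
- Enabling feature: C2 is a benzylic carbon para to the free phenol of ring B, so in the open-chain precursor it is the CH2 of a 4-alkylphenol that an oxidase can turn into a p-quinone methide; ring A sits on the ketone carbon and has no benzylic hydrogen.
- Stereochemistry: C3 (R) from ligand-controlled Rh-catalysed hydrogenation; C4 (R) from the lactone enolate aldol, trans to the arylmethyl group on the lactone (this becomes the 3,4-cis relation of CH2OH and aroyl on the oxolane); C2 (S) from substrate control in the ring closure, aryl trans to the C3 CH2OH.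

Key step: step 9

Assumption: the (S,S) antipode of Et-DuPhos is taken to deliver the R acid 6 in step 3; if the sense proved opposite, the (R,R) ligand would be used and nothing else changes.
Assumption: eugenol oxidase is obtained by heterologous expression in Escherichia coli and is used as a catalyst, not as a starting material.

**Route**

Step 1
Reactants: 1 syringaldehyde (4-hydroxy-3,5-dimethoxybenzaldehyde)
Product: 2 4-(benzyloxy)-3,5-dimethoxybenzaldehyde
Conditions: BnBr (1.2 equiv), K2CO3, DMF, 60 °C
Reagents that add atoms: benzyl bromide, BrCc1ccccc1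
Why: Williamson ether synthesis on the acidic para-formyl phenol; the benzyl ether is chosen because it should survive alkoxide, homogeneous Rh/H2, hydrides, amide base and MnO2 and then leave by neutral hydrogenolysis.

Step 2
Reactants: 2 4-(benzyloxy)-3,5-dimethoxybenzaldehyde; 3 dimethyl succinate
Product: 5 (E)-4-[4-(benzyloxy)-3,5-dimethoxyphenyl]-3-(methoxycarbonyl)but-3-enoic acid, via paraconate lactone 4 (not isolated)
Conditions: NaOMe (2 equiv), MeOH, reflux; then aq. HCl
Reagents that add atoms: none
Why: Stobbe condensation, in which the succinate enolate adds to the aldehyde, the alkoxide closes lactone 4 onto the distal ester and base-induced E1cB opening of 4 gives the E half-ester with only the remote carboxyl free.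

Step 3
Reactants: 5 (E)-4-[4-(benzyloxy)-3,5-dimethoxyphenyl]-3-(methoxycarbonyl)but-3-enoic acid
Product: 6 (R)-4-[4-(benzyloxy)-3,5-dimethoxyphenyl]-3-(methoxycarbonyl)butanoic acid
Conditions: H2 (5 bar), [Rh(cod)((S,S)-Et-DuPhos)]OTf (0.5 mol%), NaOMe (10 mol%), MeOH, 25 °C
Reagents that add atoms: none
Why: Asymmetric hydrogenation of an itaconate-type half-ester, in which carboxylate and alkene chelate rhodium and the C2-symmetric bisphospholane selects the alkene face, setting the future C3 as R; aryl benzyl ethers are inert to this homogeneous catalyst.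

Step 4
Reactants: 6 (R)-4-[4-(benzyloxy)-3,5-dimethoxyphenyl]-3-(methoxycarbonyl)butanoic acid
Product: 8 (R)-4-[4-(benzyloxy)-3,5-dimethoxybenzyl]oxolan-2-one, via hydroxy acid 7 (not isolated)
Conditions: KOH (1.0 equiv), EtOH, 0 °C; CaCl2, NaBH4, EtOH, −10 °C to rt; then 2 M HCl, rt
Reagents that add atoms: none
Why: Chemoselective ester reduction, since Ca(BH4)2 formed in the flask reduces the methyl ester but not the potassium carboxylate, and acidification lactonises hydroxy acid 7 without touching the stereocentre.

Step 5
Reactants: 8 (R)-4-[4-(benzyloxy)-3,5-dimethoxybenzyl]oxolan-2-one; 2 4-(benzyloxy)-3,5-dimethoxybenzaldehyde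
Product: 10 (3S,4R)-4-[4-(benzyloxy)-3,5-dimethoxybenzyl]-3-{[4-(benzyloxy)-3,5-dimethoxyphenyl](hydroxy)methyl}oxolan-2-one (both carbinol epimers), via lithium enolate 9 (not isolated)
Conditions: LiN(iPr)2 (1.1 equiv), THF, −78 °C; then 2, −78 °C; AcOH quench at −78 °C
Reagents that add atoms: none
Why: Aldol addition of a γ-butyrolactone lithium enolate, in which the aldehyde approaches the face opposite the β-arylmethyl group and so sets the α-carbon (future C4) trans to it, while the carbinol configuration is irrelevant because that carbon becomes the ketone in step 7.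

Step 6
Reactants: 10 the trans aldol lactone
Product: 11 (2R,3R)-2-{[4-(benzyloxy)-3,5-dimethoxyphenyl](hydroxy)methyl}-3-[4-(benzyloxy)-3,5-dimethoxybenzyl]butane-1,4-diol (both carbinol epimers)
Conditions: LiAlH4, THF, 0 °C; H2O/aq. NaOH work-up
Reagents that add atoms: none
Why: Hydride reduction of the lactone to the 1,4-diol, fast enough at 0 °C that retro-aldol cleavage should not compete, with a basic work-up so that the acid-sensitive benzylic carbinol does not cyclise; no stereocentre is touched.

Step 7
Reactants: 11 the dibenzyl triol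
Product: 12 (2R,3R)-1,4-bis[4-(benzyloxy)-3,5-dimethoxyphenyl]-2,3-bis(hydroxymethyl)butan-1-one
Conditions: activated MnO2 (15 equiv), CH2Cl2, rt
Reagents that add atoms: none
Why: Chemoselective benzylic alcohol oxidation, since MnO2 should oxidise the secondary benzylic carbinol and leave the two saturated primary alcohols, and the neutral heterogeneous medium should spare the epimerisable β-hydroxy ketone.

Step 8
Reactants: 12 the dibenzyl keto diol
Product: 13 (2R,3R)-1,4-bis(4-hydroxy-3,5-dimethoxyphenyl)-2,3-bis(hydroxymethyl)butan-1-one
Conditions: H2 (1 atm), 10% Pd/C, EtOAc, rt, stopped after two equivalents of H2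
Reagents that add atoms: none
Why: Hydrogenolysis of aryl benzyl ethers, which under neutral conditions is expected to be much faster than reduction of a para-oxygenated aryl ketone, so the carbonyl and the adjacent stereocentre should remain intact.

Step 9
Reactants: 13 the keto diol
Product: 15 ciwujiatone (2S,3R,4R in the numbering of the plan), via quinone methide 14 (not isolated)
Conditions: eugenol oxidase (recombinant flavin-dependent 4-alkylphenol oxidase of the vanillyl alcohol oxidase family, Rhodococcus jostii RHA1), air, 50 mM KH2PO4/K2HPO4 buffer pH 7.5, 10% v/v acetone, 13 at 2 mM, 25 °C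
Reagents that add atoms: none
Why: Proposed new method: the oxidase binds ring B of 13 as the phenolate and its flavin takes a hydride from the benzylic CH2 (future C2), giving p-quinone methide 14 while O2 reoxidises the flavin to H2O2; the hydroxyl of the CH2OH on the carbon next to the ketone (future C5–O1) then adds to the methide carbon, ring B rearomatises and O1–C2 is formed. The closest known reaction type is the dehydrogenation of 4-alkyl- and 4-allylphenols, 2,6-dimethoxy ones included, to p-quinone methides by vanillyl alcohol oxidase and eugenol oxidase with capture by water or an added nucleophile, so the untested elements are the lignan-sized substrate and the internal alcohol as nucleophile. The oxolane closes by a 5-exo-trig oxa-conjugate addition to the exocyclic methide carbon. The new centre C2 is controlled by the substrate: in the envelope transition state the planar quinone methide should lie on the face away from the C3 hydroxymethyl group, giving the 2,3-trans (2S) isomer. The step needs selectivity between two identical syringyl phenols and between two primary hydroxyls, and the substrate secures both, because ring A is bonded to the ketone carbon and has no benzylic hydrogen and because the C3 hydroxymethyl oxygen could only close a four-membered ring. Neutral buffer at 25 °C is chosen so that the epimerisable C4–H and the β-hydroxy ketone are not disturbed.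

**Compound list**

1 | syringaldehyde | COc1cc(C=O)cc(OC)c1O | starting material
2 | 4-(benzyloxy)-3,5-dimethoxybenzaldehyde | COc1cc(C=O)cc(OC)c1OCc1ccccc1 | intermediate
3 | dimethyl succinate | COC(=O)CCC(=O)OC | starting material
4 | paraconate lactone: methyl 2-[4-(benzyloxy)-3,5-dimethoxyphenyl]-5-oxooxolane-3-carboxylate (stereoisomer mixture; not isolated) | COC(=O)C1CC(=O)OC1c1cc(OC)c(OCc2ccccc2)c(OC)c1 | intermediate
5 | (E)-4-[4-(benzyloxy)-3,5-dimethoxyphenyl]-3-(methoxycarbonyl)but-3-enoic acid | COC(=O)/C(CC(=O)O)=C/c1cc(OC)c(OCc2ccccc2)c(OC)c1 | intermediate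
6 | (R)-4-[4-(benzyloxy)-3,5-dimethoxyphenyl]-3-(methoxycarbonyl)butanoic acid | COC(=O)[C@@H](CC(=O)O)Cc1cc(OC)c(OCc2ccccc2)c(OC)c1 | intermediate
7 | hydroxy acid: (R)-4-[4-(benzyloxy)-3,5-dimethoxyphenyl]-3-(hydroxymethyl)butanoic acid (not isolated) | OC[C@@H](CC(=O)O)Cc1cc(OC)c(OCc2ccccc2)c(OC)c1 | intermediate
8 | (R)-4-[4-(benzyloxy)-3,5-dimethoxybenzyl]oxolan-2-one | O=C1C[C@@H](Cc2cc(OC)c(OCc3ccccc3)c(OC)c2)CO1 | intermediate
9 | lithium enolate of 8 (not isolated) | [Li+].[O-]C1=C[C@@H](Cc2cc(OC)c(OCc3ccccc3)c(OC)c2)CO1 | intermediate
10 | (3S,4R)-4-[4-(benzyloxy)-3,5-dimethoxybenzyl]-3-{[4-(benzyloxy)-3,5-dimethoxyphenyl](hydroxy)methyl}oxolan-2-one (both carbinol epimers) | OC(c1cc(OC)c(OCc2ccccc2)c(OC)c1)[C@H]3C(=O)OC[C@@H]3Cc4cc(OC)c(OCc5ccccc5)c(OC)c4 | intermediate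
11 | (2R,3R)-2-{[4-(benzyloxy)-3,5-dimethoxyphenyl](hydroxy)methyl}-3-[4-(benzyloxy)-3,5-dimethoxybenzyl]butane-1,4-diol (both carbinol epimers) | COc1cc(C(O)[C@@H](CO)[C@H](CO)Cc2cc(OC)c(OCc3ccccc3)c(OC)c2)cc(OC)c1OCc1ccccc1 | intermediate
12 | (2R,3R)-1,4-bis[4-(benzyloxy)-3,5-dimethoxyphenyl]-2,3-bis(hydroxymethyl)butan-1-one | COc1cc(C(=O)[C@@H](CO)[C@H](CO)Cc2cc(OC)c(OCc3ccccc3)c(OC)c2)cc(OC)c1OCc1ccccc1 | intermediate
13 | (2R,3R)-1,4-bis(4-hydroxy-3,5-dimethoxyphenyl)-2,3-bis(hydroxymethyl)butan-1-one | COc1cc(C(=O)[C@@H](CO)[C@H](CO)Cc2cc(OC)c(O)c(OC)c2)cc(OC)c1O | intermediate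
14 | p-quinone methide of 13: 4-[(2R,3R)-4-(4-hydroxy-3,5-dimethoxyphenyl)-2,3-bis(hydroxymethyl)-4-oxobutylidene]-2,6-dimethoxycyclohexa-2,5-dien-1-one (not isolated) | COC1=CC(=C[C@@H](CO)[C@H](CO)C(=O)c2cc(OC)c(O)c(OC)c2)C=C(OC)C1=O | intermediate
15 | ciwujiatone, [(3R,4R,5S)-5-(4-hydroxy-3,5-dimethoxyphenyl)-4-(hydroxymethyl)oxolan-3-yl](4-hydroxy-3,5-dimethoxyphenyl)methanone | COc1cc(C(=O)[C@H]2CO[C@H](c3cc(OC)c(O)c(OC)c3)[C@H]2CO)cc(OC)c1O | target

**Step count**

Total steps: 9. Longest linear sequence: 9 steps (1 → 2 → 5 → 6 → 8 → 10 → 11 → 12 → 13 → 15); aldehyde 2 enters a second time in step 5.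

**Steps most likely to fail**

1. Step 9 (the step marked as a proposed new method). The oxidase may not bind or turn over a substrate of this size. Water may capture the quinone methide in competition with the internal hydroxyl. The enzyme may also dehydrogenate the product again at its remaining benzylic hydrogen. Fallback with known chemistry: the quinone methide is generated chemically instead of enzymatically, so that selectivity rests on the redox difference between the two phenols and not on an active site. Keto diol 13 would be treated with DDQ (1.0 equiv) in 1,4-dioxane at 0 °C to rt. The electron-rich 4-alkyl-2,6-dimethoxyphenol of ring B should be dehydrogenated to the same quinone methide 14, while the acyl-substituted phenol of ring A is too electron-poor and has no benzylic hydrogen. 14 should then cyclise as in the main route. The fallback sets out from 13 and comes back at 15; no compound outside the compound list arises (F0).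

2. Step 7. Oxidation at the hindered benzylic carbinol may stall. The 1,4-diol may be over-oxidised towards a lactol or lactone. The β-hydroxy ketone may lose water on the oxide surface. Fallback: the primary hydroxyls are masked and a homogeneous oxidant is used. Triol 11 with TBSCl (2.1 equiv) and imidazole in CH2Cl2 at 0 °C should give the bis(tert-butyldimethylsilyl) ether of the two primary hydroxyls F1, the hindered secondary benzylic hydroxyl staying free. Dess–Martin periodinane with NaHCO3 in CH2Cl2 should then give the silylated ketone F2. HF·pyridine in THF/pyridine at 0 °C should remove both silyl groups under non-basic conditions. The fallback sets out from 11 and comes back at 12.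

3. Step 8. Reduction or hydrogenolysis of the aryl ketone may compete with debenzylation, and the α-centre may epimerise on the catalyst support. Fallback: the benzyl groups are removed before any ketone exists and replaced by silyl groups. Triol 11 with H2 and 10% Pd/C in EtOAc should give the bis-phenol triol F3. TBSCl (4.2 equiv) and imidazole in DMF at 0 °C should silylate both phenols and both primary hydroxyls to give the tetrakis(silyl ether) F4, with the hindered secondary benzylic hydroxyl left free. Dess–Martin periodinane with NaHCO3 in CH2Cl2 should give the silylated ketone F5. Bu4NF buffered with AcOH (1:1) in THF at 0 °C to rt should then release all four hydroxyls under near-neutral conditions. The fallback sets out from 11 and comes back at 13.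

**Further compounds**

F0 | step 9 | none | none
F1 | step 7 | bis-O-(tert-butyldimethylsilyl) ether of triol 11 at both primary hydroxyls (both carbinol epimers) | COc1cc(C(O)[C@@H](CO[Si](C)(C)C(C)(C)C)[C@H](CO[Si](C)(C)C(C)(C)C)Cc2cc(OC)c(OCc3ccccc3)c(OC)c2)cc(OC)c1OCc1ccccc1
F2 | step 7 | (2R,3R)-1,4-bis[4-(benzyloxy)-3,5-dimethoxyphenyl]-2,3-bis{[(tert-butyldimethylsilyl)oxy]methyl}butan-1-one | COc1cc(C(=O)[C@@H](CO[Si](C)(C)C(C)(C)C)[C@H](CO[Si](C)(C)C(C)(C)C)Cc2cc(OC)c(OCc3ccccc3)c(OC)c2)cc(OC)c1OCc1ccccc1
F3 | step 8 | (2R,3R)-2-[hydroxy(4-hydroxy-3,5-dimethoxyphenyl)methyl]-3-(4-hydroxy-3,5-dimethoxybenzyl)butane-1,4-diol (both carbinol epimers) | COc1cc(C(O)[C@@H](CO)[C@H](CO)Cc2cc(OC)c(O)c(OC)c2)cc(OC)c1O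
F4 | step 8 | tetrakis-O-(tert-butyldimethylsilyl) ether of F3 at both phenols and both primary hydroxyls (both carbinol epimers) | COc1cc(C(O)[C@@H](CO[Si](C)(C)C(C)(C)C)[C@H](CO[Si](C)(C)C(C)(C)C)Cc2cc(OC)c(O[Si](C)(C)C(C)(C)C)c(OC)c2)cc(OC)c1O[Si](C)(C)C(C)(C)C
F5 | step 8 | (2R,3R)-1,4-bis{4-[(tert-butyldimethylsilyl)oxy]-3,5-dimethoxyphenyl}-2,3-bis{[(tert-butyldimethylsilyl)oxy]methyl}butan-1-one | COc1cc(C(=O)[C@@H](CO[Si](C)(C)C(C)(C)C)[C@H](CO[Si](C)(C)C(C)(C)C)Cc2cc(OC)c(O[Si](C)(C)C(C)(C)C)c(OC)c2)cc(OC)c1O[Si](C)(C)C(C)(C)C
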